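**Plan**
1. Retrosynthesis first cuts the two ring–CH2 bonds that tie ring A (the 4,4-dimethyl triketone ring) and ring C (the methoxy-methyl aryl ketone) to the central ring B. It then cuts, inside ring A, the bond from the ring ketone carbon to the butyryl-bearing carbon and the bond from the enol carbon to the C(CH3)2 carbon.
2. Enabling feature: the six carbons of ring A alternate carbonyl-level and nucleophilic carbons (a cyclohexane-1,3,5-trione that the C(CH3)2 carbon keeps from aromatising). The ring is therefore a malonyl unit (ring C=O, the CH that later bears the bridge, enol carbon) joined to the α, carbonyl and α' carbons of an isopropyl ketone.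
3. Forward, ring A is made first in one double C-acylation of a regiodefined 2-silyloxy-4-methoxy diene with malonyl dichloride. This gives butyrylfilicinic acid with the quaternary carbon and the butyryl group in place.
4. Ring C (aspidinol) is made from 2,4,6-trihydroxytoluene and its Mannich base is joined to purchased ring B (phlorbutyrophenone). A second Mannich base on ring B then takes up ring A, so the chain grows C, then B, then A.
5. Stereochemistry: the target has no stereocentre; only enol tautomers and a transient enol-ether geometry occur, and neither needs control.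

Key step: step 4

Remark: the target is achiral and is drawn as one enol tautomer of its ring A β-triketone; all ring A compounds are written in the matching tautomer. 2,4,6-Trihydroxytoluene and 1-(2,4,6-trihydroxyphenyl)butan-1-one are taken as purchasable.

**Route**

Step 1
Reactants: 1 pent-1-yne; 2 2-methylpropanoyl chloride
Product: 3 2-methyloct-4-yn-3-one
Conditions: PdCl2(PPh3)2 (2 mol%), CuI (4 mol%), Et3N (1.2 equiv), THF, rt
Reagents that add atoms: none
Why: Acyl Sonogashira coupling of a terminal alkyne with an acid chloride should give the ynone directly under conditions mild enough to leave the α-branched acyl chloride intact.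

Step 2
Reactants: 3 2-methyloct-4-yn-3-one
Product: 4 (E)-5-methoxy-2-methyloct-4-en-3-one
Conditions: NaOMe (0.1 equiv), MeOH, 0 °C to rt
Reagents that add atoms: methanol, CO
Why: Base-catalysed oxa-Michael addition of methanol to the ynone places the methoxy group only on the propyl-bearing carbon, which fixes a regiochemistry that O-methylation of the free β-diketone could not; the E isomer should prevail and the geometry is lost later in any case.

Step 3
Reactants: 4 (E)-5-methoxy-2-methyloct-4-en-3-one
Product: 5 [(4E)-5-methoxy-2-methylocta-2,4-dien-3-yl]oxy-trimethylsilane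
Conditions: LiN(iPr)2 (1.1 equiv), THF, −78 °C; Me3SiCl (1.3 equiv), −78 °C to rt; pentane, filtration, distillation
Reagents that add atoms: chlorotrimethylsilane, C[Si](C)(C)Cl
Why: Kinetic deprotonation of a β-alkoxy enone occurs at the α' carbon (Stork–Danheiser regiochemistry), here the isopropyl methine as the only α' hydrogen, and O-silylation gives the 2-silyloxy-4-methoxy diene (Danishefsky-type diene formation).

Step 4
Reactants: 5 [(4E)-5-methoxy-2-methylocta-2,4-dien-3-yl]oxy-trimethylsilane; 6 propanedioyl dichloride (malonyl dichloride)
Product: 9 butyrylfilicinic acid (2-butanoyl-3,5-dihydroxy-4,4-dimethylcyclohexa-2,5-dien-1-one), via keto acyl chloride 7 (not isolated), via exocyclic methyl enol ether 8 (not isolated)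
Conditions: 5 added slowly to 6 (1.2 equiv), CH2Cl2, −78 to 0 °C; then Et3N (3 equiv), DMAP (0.1 equiv), 0 °C to rt; then 1 M HCl, THF, rt
Reagents that add atoms: water, O
Why: Proposed new method: the tetrasubstituted diene terminus, pushed by the silyloxy oxygen and vinylogously by the methoxy oxygen, should C-acylate one COCl group of malonyl dichloride with loss of Me3SiCl and so form the bond from the future C(CH3)2 carbon to a ring carbonyl, after which the α-carbon of the β-methoxy enone in 7 attacks the second acyl chloride (or the acylketene that Et3N makes from it) and forms the bond between the butyryl-bearing carbon and the other ring carbonyl. The closest known reaction types are the Effenberger α,α'-annulation of ketone enol ethers with malonyl dichloride and the formal [3+3] cyclisation of 1,3-bis(silyloxy)-1,3-dienes with 1,3-dielectrophiles. Ring A closes in a 6-(enolexo)-exo-trig acylation, and no stereocentre is formed. The step needs site selectivity between the two α-carbons of the central ketone, which the substrate secures because the butyryl-side carbonyl is locked as its methyl enol ether and only the isopropyl side carries the silyl enol ether. It also needs C- over O-acylation in the ring closure: any enol lactone from O-closure is an enol ester of a β-diketone that Et3N/DMAP acyl transfer should funnel to the fully enolised β-triketone, the thermodynamic sink, while slow inverse addition holds back 2:1 adducts. Aqueous acid finally hydrolyses the exocyclic methyl enol ether of 8 to the butyryl ketone.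

Step 5
Reactants: 10 2,4,6-trihydroxytoluene; 11 butanoyl chloride
Product: 12 1-(2,4,6-trihydroxy-3-methylphenyl)butan-1-one
Conditions: AlCl3 (3.5 equiv), PhNO2/CH2Cl2, 0 to 40 °C; then 1 M HCl
Reagents that add atoms: none
Why: Friedel–Crafts C-acylation of the phloroglucinol nucleus should stop at the mono-ketone because the two free ring positions are equivalent and the first acyl group deactivates the ring.

Step 6
Reactants: 12 1-(2,4,6-trihydroxy-3-methylphenyl)butan-1-one
Product: 13 aspidinol (1-(2,6-dihydroxy-4-methoxy-3-methylphenyl)butan-1-one)
Conditions: Me2SO4 (1.0 equiv), K2CO3 (1.0 equiv), acetone, rt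
Reagents that add atoms: dimethyl sulfate, COS(=O)(=O)OC
Why: The hydroxyl para to the ketone is the most acidic and is not hydrogen-bonded to the carbonyl, so one equivalent of base and a hard methylating agent should give regioselective Williamson O-methylation there.

Step 7
Reactants: 13 aspidinol
Product: 14 1-[3-[(dimethylamino)methyl]-2,6-dihydroxy-4-methoxy-5-methylphenyl]butan-1-one
Conditions: [Me2N=CH2]I (1.1 equiv), Et3N (1.2 equiv), CH2Cl2, 0 °C to rt
Reagents that add atoms: N,N-dimethylmethyleneiminium iodide, C=[N+](C)C.[I-]
Why: Mannich aminomethylation of an electron-rich phenol, directed to the only free nuclear carbon.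

Step 8
Reactants: 14 Mannich base of aspidinol; 15 1-(2,4,6-trihydroxyphenyl)butan-1-one (phlorbutyrophenone)
Product: 17 1-[3-[(3-butanoyl-2,4-dihydroxy-6-methoxy-5-methylphenyl)methyl]-2,4,6-trihydroxyphenyl]butan-1-one, via ortho-quinone methide 16 (not isolated)
Conditions: 15 (3 equiv), 1,4-dioxane, 90 °C, N2
Reagents that add atoms: none
Why: Thermal loss of dimethylamine from the ortho-hydroxybenzylamine gives an ortho-quinone methide that the phloroglucinol nucleus of 15 captures by conjugate C-alkylation; excess 15 should suppress double alkylation, and 14 has no free nuclear carbon with which to self-condense.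

Step 9
Reactants: 17 the ring B–ring C dimer
Product: 18 1-[3-[(3-butanoyl-2,4-dihydroxy-6-methoxy-5-methylphenyl)methyl]-5-[(dimethylamino)methyl]-2,4,6-trihydroxyphenyl]butan-1-one
Conditions: [Me2N=CH2]I (1.1 equiv), Et3N (1.2 equiv), CH2Cl2/THF, 0 °C to rt
Reagents that add atoms: N,N-dimethylmethyleneiminium iodide, C=[N+](C)C.[I-]
Why: Mannich aminomethylation at the single free nuclear CH, which lies on ring B because ring C is fully substituted.

Step 10
Reactants: 18 Mannich base of the dimer; 9 butyrylfilicinic acid
Product: 20 2-butanoyl-6-[[3-butanoyl-5-[(3-butanoyl-2,4-dihydroxy-6-methoxy-5-methylphenyl)methyl]-2,4,6-trihydroxyphenyl]methyl]-3,5-dihydroxy-4,4-dimethylcyclohexa-2,5-dien-1-one, via ortho-quinone methide 19 (not isolated)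
Conditions: 9 (1.2 equiv), 1,4-dioxane, 80 °C, N2
Reagents that add atoms: none
Why: Retro-Mannich loss of dimethylamine gives the ortho-quinone methide on ring B, and the ring CH of the β-triketone 9, the most acidic and most nucleophilic carbon present, should add to it in a Michael reaction, with rearomatisation of ring B completing the second methylene bridge.

**Compound list**
1 | pent-1-yne | C#CCCC | starting material
2 | 2-methylpropanoyl chloride | CC(C)C(=O)Cl | starting material
3 | 2-methyloct-4-yn-3-one | CCCC#CC(=O)C(C)C | intermediate
4 | (E)-5-methoxy-2-methyloct-4-en-3-one | CO/C(CCC)=C/C(=O)C(C)C | intermediate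
5 | [(4E)-5-methoxy-2-methylocta-2,4-dien-3-yl]oxy-trimethylsilane | CO/C(CCC)=C/C(O[Si](C)(C)C)=C(C)C | intermediate
6 | propanedioyl dichloride (malonyl dichloride) | O=C(Cl)CC(=O)Cl | starting material
7 | (E)-7-methoxy-4,4-dimethyl-3,5-dioxodec-6-enoyl chloride | CO/C(CCC)=C/C(=O)C(C)(C)C(=O)CC(=O)Cl | intermediate (not isolated)
8 | 2-(1-methoxybutylidene)-4,4-dimethylcyclohexane-1,3,5-trione (double-bond geometry not defined) | CCCC(OC)=C1C(=O)CC(=O)C(C)(C)C1=O | intermediate (not isolated)
9 | butyrylfilicinic acid, 2-butanoyl-3,5-dihydroxy-4,4-dimethylcyclohexa-2,5-dien-1-one | CCCC(=O)C1=C(O)C(C)(C)C(O)=CC1=O | intermediate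
10 | 2,4,6-trihydroxytoluene | Cc1c(O)cc(O)cc1O | starting material
11 | butanoyl chloride | CCCC(=O)Cl | starting material
12 | 1-(2,4,6-trihydroxy-3-methylphenyl)butan-1-one | CCCC(=O)c1c(O)cc(O)c(C)c1O | intermediate
13 | aspidinol, 1-(2,6-dihydroxy-4-methoxy-3-methylphenyl)butan-1-one | CCCC(=O)c1c(O)cc(OC)c(C)c1O | intermediate
14 | 1-[3-[(dimethylamino)methyl]-2,6-dihydroxy-4-methoxy-5-methylphenyl]butan-1-one | CCCC(=O)c1c(O)c(CN(C)C)c(OC)c(C)c1O | intermediate
15 | 1-(2,4,6-trihydroxyphenyl)butan-1-one (phlorbutyrophenone) | CCCC(=O)c1c(O)cc(O)cc1O | starting material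
16 | 2-butanoyl-3-hydroxy-5-methoxy-4-methyl-6-methylidenecyclohexa-2,4-dien-1-one | C=C1C(=O)C(C(=O)CCC)=C(O)C(C)=C1OC | intermediate (not isolated)
17 | 1-[3-[(3-butanoyl-2,4-dihydroxy-6-methoxy-5-methylphenyl)methyl]-2,4,6-trihydroxyphenyl]butan-1-one | CCCC(=O)c1c(O)cc(O)c(Cc2c(O)c(C(=O)CCC)c(O)c(C)c2OC)c1O | intermediate
18 | 1-[3-[(3-butanoyl-2,4-dihydroxy-6-methoxy-5-methylphenyl)methyl]-5-[(dimethylamino)methyl]-2,4,6-trihydroxyphenyl]butan-1-one | CCCC(=O)c1c(O)c(CN(C)C)c(O)c(Cc2c(O)c(C(=O)CCC)c(O)c(C)c2OC)c1O | intermediate
19 | 2-butanoyl-4-[(3-butanoyl-2,4-dihydroxy-6-methoxy-5-methylphenyl)methyl]-3,5-dihydroxy-6-methylidenecyclohexa-2,4-dien-1-one | C=C1C(=O)C(C(=O)CCC)=C(O)C(Cc2c(O)c(C(=O)CCC)c(O)c(C)c2OC)=C1O | intermediate (not isolated)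
20 | 2-butanoyl-6-[[3-butanoyl-5-[(3-butanoyl-2,4-dihydroxy-6-methoxy-5-methylphenyl)methyl]-2,4,6-trihydroxyphenyl]methyl]-3,5-dihydroxy-4,4-dimethylcyclohexa-2,5-dien-1-one | CCCC(=O)C1=C(O)C(C)(C)C(O)=C(Cc2c(O)c(Cc3c(O)c(C(=O)CCC)c(O)c(C)c3OC)c(O)c(C(=O)CCC)c2O)C1=O | target

**Count and risks**
Total step count: 10. Longest linear sequence: 6 steps (steps 5, 6, 7, 8, 9, 10).

Steps most likely to fail:

Step 4 (the step that goes beyond known chemistry). Ring closure may run through oxygen to an enol lactone that does not isomerise, the diene may be protodesilylated before it is acylated, or two diene molecules may attack one malonyl dichloride. The fallback uses known chemistry, sets out from 15 and comes back to the route at 9. Compound 15 is treated with iodomethane and NaOMe in methanol at 0 °C to rt, the classical dearomatising geminal C-methylation of an acylphloroglucinol, and 9 is separated from the mono- and trimethylated congeners. This fallback makes no new compound (F0) and replaces steps 1 to 4.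

Step 10. Either methylene bridge may cleave reversibly by retro-Michael reaction at the reaction temperature, which would exchange the units and lead to symmetrical dimers, or the amine may be lost too slowly from the ammonium salt that the acidic triketone forms with 18. The fallback reverses the roles of the partners, sets out from 9 and 17 and comes back at 20. Compound 9 is aminomethylated with [Me2N=CH2]I to the Mannich base 2-butanoyl-6-[(dimethylamino)methyl]-3,5-dihydroxy-4,4-dimethylcyclohexa-2,5-dien-1-one F1. F1 and 17 are then warmed in dioxane, so that the exocyclic enone formed from ring A by loss of dimethylamine is the acceptor and the free nuclear CH of ring B in 17 is the donor. Steps 9 and 10 are replaced.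

Step 6. Methylation may go too far, may occur at a chelated ortho hydroxyl, or may occur on carbon. The fallback sets the pattern by chelation-directed dealkylation instead of selective alkylation, sets out from 11 and comes back at 13. Compound 11 acylates purchased 2,4,6-trimethoxytoluene F2 (AlCl3, CH2Cl2) to 1-(2,4,6-trimethoxy-3-methylphenyl)butan-1-one F3. BCl3 in CH2Cl2 then cleaves the two methoxy groups ortho to the ketone through the boron chelate and spares the para methoxy group, which gives 13. Steps 5 and 6 are replaced.

**Further compounds**
F0 | step 4 | none | none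
F1 | step 10 | 2-butanoyl-6-[(dimethylamino)methyl]-3,5-dihydroxy-4,4-dimethylcyclohexa-2,5-dien-1-one | CCCC(=O)C1=C(O)C(C)(C)C(O)=C(CN(C)C)C1=O
F2 | step 6 | 2,4,6-trimethoxytoluene (purchased) | Cc1c(OC)cc(OC)cc1OC
F3 | step 6 | 1-(2,4,6-trimethoxy-3-methylphenyl)butan-1-one | CCCC(=O)c1c(OC)cc(OC)c(C)c1OC
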